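**Retrosynthetic overview**
1. Last bond made: the malate ester C–O. The ω-hydroxy lactone diacid opens O-trifluoroacetyl-(R)-malic anhydride at its activated carbonyl. The anhydride (fragment C) comes from maleic acid by enzymatic hydration.
2. Both carboxyl groups of the core are unmasked together, one from a vinyl group and one from a 2-furyl group, by a single oxidative cleavage.
3. Key disconnection: the bond between the quaternary lactone carbon and the neighbouring methine. It is made by CuH-catalysed reductive coupling of a C13 terminal allene (fragment B) with a 2-furyl γ-keto ester (fragment A), and both core stereocentres are set here.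
4. Fragment B comes from a C6 Grignard reagent and a C7 allenyl tosylate by copper-catalysed sp3–sp3 coupling. Fragment A comes from furfural and methyl acrylate by a Stetter reaction.
5. Ring order: the γ-lactone is the only ring built, and it closes in the key coupling. The furan is brought in and later destroyed, and the anhydride ring of fragment C is only a transient activating device.

Assumption: the SMILES is read as (2R)-malate ester, (1R) side-chain methine and (2S) lactone carbon; the facial sense written for (R,R)-Ph-BPE in step 6 is assigned by analogy, and the mirror-image ligand is used if a model run shows the opposite sense.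

**Step 1**
Reactants: 1 furfural (furan-2-carbaldehyde); 2 methyl acrylate
Product: 3 methyl 4-(furan-2-yl)-4-oxobutanoate
Conditions: 3-benzyl-5-(2-hydroxyethyl)-4-methylthiazolium chloride (10 mol %), Et3N (30 mol %), 1,4-dioxane, 80 °C
Reagents that add atoms: none
Why: Stetter reaction, in which the thiazol-2-ylidene turns the aldehyde into an acyl anion equivalent that adds 1,4 to the acrylate, a classical pairing for furfural that creates no stereocentre.

**Step 2**
Reactants: 4 hex-5-yn-1-ol
Product: 6 hepta-5,6-dien-1-ol, via propargylic amine 5 (not isolated)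
Conditions: (CH2O)n (2.5 equiv), Cy2NH (1.8 equiv), CuI (0.5 equiv), 1,4-dioxane, reflux
Reagents that add atoms: formaldehyde (from paraformaldehyde), C=O
Why: Crabbé–Ma allene homologation, in which CuI-promoted Mannich coupling of alkyne, formaldehyde and Cy2NH gives 5, whose copper-bound alkyne takes a hydride from an N-cyclohexyl C–H and expels the imine to leave the terminal allene, a sequence that tolerates the free primary alcohol.

**Step 3**
Reactants: 6 hepta-5,6-dien-1-ol
Product: 7 hepta-5,6-dien-1-yl 4-methylbenzenesulfonate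
Conditions: TsCl, Et3N, 4-(dimethylamino)pyridine (5 mol %), CH2Cl2, 0 °C to rt
Reagents that add atoms: 4-methylbenzenesulfonyl chloride, Cc1ccc(cc1)S(=O)(=O)Cl
Why: Standard sulfonylation of a primary alcohol, which gives a leaving group suited to copper-catalysed Grignard coupling and leaves the allene untouched.

**Step 4**
Reactants: 8 6-bromohexan-1-ol
Product: 9 tert-butyl[(6-bromohexyl)oxy]diphenylsilane
Conditions: TBDPSCl, imidazole, CH2Cl2, rt
Reagents that add atoms: tert-butyl(chloro)diphenylsilane, CC(C)(C)[Si](Cl)(c1ccccc1)c1ccccc1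
Why: Imidazole-assisted silyl ether protection, with TBDPS chosen because it survives Grignard formation, CuH/silane and RuO4.

**Step 5**
Reactants: 9 tert-butyl[(6-bromohexyl)oxy]diphenylsilane; 7 hepta-5,6-dien-1-yl 4-methylbenzenesulfonate
Product: 11 tert-butyl(diphenyl)(trideca-11,12-dien-1-yloxy)silane, via Grignard reagent 10 (not isolated)
Conditions: 9, Mg, THF, 40 °C; then 7, Li2CuCl4 (5 mol %), THF, −78 °C to rt
Reagents that add atoms: none
Why: Kochi–Schlosser copper-catalysed sp3–sp3 cross-coupling, in which the cuprate formed from 10 and Li2CuCl4 displaces the primary tosylate in an SN2 manner faster than it can touch the unactivated allene or the silyl ether, joining C6 and C7 into the C13 chain.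

**Step 6**
Reactants: 3 methyl 4-(furan-2-yl)-4-oxobutanoate; 11 tert-butyl(diphenyl)(trideca-11,12-dien-1-yloxy)silane
Product: 13 (5S)-5-[(3S)-13-{[tert-butyl(diphenyl)silyl]oxy}tridec-1-en-3-yl]-5-(furan-2-yl)oxolan-2-one, via copper alkoxide 12 (not isolated)
Conditions: Cu(OAc)2 (5 mol %), (R,R)-Ph-BPE [1,2-bis((2R,5R)-2,5-diphenylphospholan-1-yl)ethane] (6 mol %), (MeO)2MeSiH (1.5 equiv), 11 (1.2 equiv), MTBE, 0 °C, 3 added over 6 h, then rt
Reagents that add atoms: none
Why: Proposed new method: L*CuH made from Cu(OAc)2, the diphosphine and the silane hydrocuprates the terminal C=C of 11 (H to the central carbon), the σ-allylcopper isomers interconvert by 1,3-shift and the E isomer hands its γ-carbon to the Si face of ketone 3 through a closed chair with furyl equatorial, the ester arm axial and the C10 chain pseudo-equatorial, so that the (5S) carbinol carbon and the (3S) methine arise together in the anti relationship, after which alkoxide 12 closes on its own methyl ester to build the lactone ring and release CuOMe, which the silane returns to CuH; the closest known reaction type is the CuH-catalysed enantioselective allylation of simple aryl methyl ketones with terminal allenes (with copper hydride reductive aldol–lactonisation as the model for the ring closure), which has not been shown on a furyl γ-keto ester with lactonising turnover or for pairing such a quaternary carbinol with an unbranched alkyl allene.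

**Step 7**
Reactants: 13 (5S)-5-[(3S)-13-{[tert-butyl(diphenyl)silyl]oxy}tridec-1-en-3-yl]-5-(furan-2-yl)oxolan-2-one
Product: 14 (2S)-2-[(1R)-11-{[tert-butyl(diphenyl)silyl]oxy}-1-carboxyundecyl]-5-oxooxolane-2-carboxylic acid
Conditions: RuCl3·xH2O (5 mol %), NaIO4 (12 equiv), EtOAc/MeCN/H2O 2:2:3, 0 °C to rt
Reagents that add atoms: sodium periodate (oxygen carried over by RuO4), [Na+].[O-]I(=O)(=O)=O; water, O
Why: RuO4 oxidative cleavage, which degrades the monosubstituted alkene and the electron-rich furan to CO2H in one operation while lactone and TBDPS ether resist, and since no bond at either stereocentre is broken the geometry of 13 is kept (the methine descriptor changes from S to R only because the priorities change).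

**Step 8**
Reactants: 14 (2S)-2-[(1R)-11-{[tert-butyl(diphenyl)silyl]oxy}-1-carboxyundecyl]-5-oxooxolane-2-carboxylic acid
Product: 15 (2S)-2-[(1R)-1-carboxy-11-hydroxyundecyl]-5-oxooxolane-2-carboxylic acid
Conditions: HF·pyridine, THF, 0 °C to rt
Reagents that add atoms: none
Why: Fluoride-driven desilylation under mildly acidic conditions, which leaves the lactone, both acids and the α-stereocentre untouched.

**Step 9**
Reactants: 16 maleic acid
Product: 19 (R)-malic acid, via disodium maleate 17 (not isolated), via disodium (R)-malate 18 (not isolated)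
Conditions: aq NaOH (2 equiv, pH 8), maleate hydratase (EC 4.2.1.31, permeabilised Pseudomonas pseudoalcaligenes cells), 30 °C; then HCl (2 equiv), continuous extraction with Et2O
Reagents that add atoms: water, O
Why: Enzymatic hydration (lyase catalysis), in which maleate hydratase adds water across the cis double bond and releases only the (R)-hydroxy acid in over 99 % ee, which sets the malate stereocentre.

**Step 10**
Reactants: 19 (R)-malic acid
Product: 20 (3R)-2,5-dioxooxolan-3-yl trifluoroacetate
Conditions: (CF3CO)2O (3 equiv), neat, 0 °C to rt; volatiles removed in vacuo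
Reagents that add atoms: trifluoroacetic anhydride, O=C(OC(=O)C(F)(F)F)C(F)(F)F
Why: Dehydrative cyclic anhydride formation with concomitant O-trifluoroacetylation, a standard activation of malic acid that never breaks the C–O bond at the stereocentre, so the (R) configuration is kept.

**Step 11**
Reactants: 15 (2S)-2-[(1R)-1-carboxy-11-hydroxyundecyl]-5-oxooxolane-2-carboxylic acid; 20 (3R)-2,5-dioxooxolan-3-yl trifluoroacetate
Product: 22 (2S)-2-[(1R)-1-carboxy-11-{[(2R)-3-carboxy-2-hydroxypropanoyl]oxy}undecyl]-5-oxooxolane-2-carboxylic acid, via trifluoroacetate ester 21 (not isolated)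
Conditions: 20 (2.5 equiv), THF, 0 °C to rt; then H2O, rt; reversed-phase chromatography
Reagents that add atoms: none
Why: Regioselective alcoholysis of an unsymmetrical cyclic anhydride, in which the primary alcohol attacks the carbonyl next to the electron-withdrawing trifluoroacetoxy group to give the 1-ester with the 4-acid free, the hindered acids of 15 stay spectators, water then cleaves the labile trifluoroacetate, and no stereocentre is touched.

**Compound list**
1 | furfural (furan-2-carbaldehyde) | O=Cc1ccco1 | starting material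
2 | methyl acrylate | C=CC(=O)OC | starting material
3 | methyl 4-(furan-2-yl)-4-oxobutanoate | COC(=O)CCC(=O)c1ccco1 | intermediate
4 | hex-5-yn-1-ol | C#CCCCCO | starting material
5 | 7-(dicyclohexylamino)hept-5-yn-1-ol | OCCCCC#CCN(C1CCCCC1)C1CCCCC1 | intermediate (not isolated)
6 | hepta-5,6-dien-1-ol | C=C=CCCCCO | intermediate
7 | hepta-5,6-dien-1-yl 4-methylbenzenesulfonate | C=C=CCCCCOS(=O)(=O)c1ccc(C)cc1 | intermediate
8 | 6-bromohexan-1-ol | OCCCCCCBr | starting material
9 | tert-butyl[(6-bromohexyl)oxy]diphenylsilane | CC(C)(C)[Si](OCCCCCCBr)(c1ccccc1)c1ccccc1 | intermediate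
10 | (6-{[tert-butyl(diphenyl)silyl]oxy}hexyl)magnesium bromide | CC(C)(C)[Si](OCCCCCC[Mg]Br)(c1ccccc1)c1ccccc1 | intermediate (not isolated)
11 | tert-butyl(diphenyl)(trideca-11,12-dien-1-yloxy)silane | C=C=CCCCCCCCCCCO[Si](c1ccccc1)(c1ccccc1)C(C)(C)C | intermediate
12 | (Ph-BPE)Cu alkoxide of methyl (4S,5S)-15-{[tert-butyl(diphenyl)silyl]oxy}-5-ethenyl-4-(furan-2-yl)-4-hydroxypentadecanoate (diphosphine on copper not drawn) | CC(C)(C)[Si](c1ccccc1)(c1ccccc1)OCCCCCCCCCC[C@@H](C=C)[C@](O[Cu])(c1ccco1)CCC(=O)OC | intermediate (not isolated)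
13 | (5S)-5-[(3S)-13-{[tert-butyl(diphenyl)silyl]oxy}tridec-1-en-3-yl]-5-(furan-2-yl)oxolan-2-one | CC(C)(C)[Si](c1ccccc1)(c1ccccc1)OCCCCCCCCCC[C@@H](C=C)[C@]1(c2ccco2)CCC(=O)O1 | intermediate
14 | (2S)-2-[(1R)-11-{[tert-butyl(diphenyl)silyl]oxy}-1-carboxyundecyl]-5-oxooxolane-2-carboxylic acid | CC(C)(C)[Si](c1ccccc1)(c1ccccc1)OCCCCCCCCCC[C@@H](C(=O)O)[C@]1(C(=O)O)CCC(=O)O1 | intermediate
15 | (2S)-2-[(1R)-1-carboxy-11-hydroxyundecyl]-5-oxooxolane-2-carboxylic acid | OCCCCCCCCCC[C@@H](C(=O)O)[C@]1(C(=O)O)CCC(=O)O1 | intermediate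
16 | maleic acid | O=C(O)/C=C\C(=O)O | starting material
17 | disodium maleate | [Na+].[Na+].[O-]C(=O)/C=C\C(=O)[O-] | intermediate (not isolated)
18 | disodium (R)-malate | [Na+].[Na+].[O-]C(=O)C[C@@H](O)C(=O)[O-] | intermediate (not isolated)
19 | (R)-malic acid | O=C(O)C[C@@H](O)C(=O)O | intermediate
20 | (3R)-2,5-dioxooxolan-3-yl trifluoroacetate | O=C1C[C@@H](OC(=O)C(F)(F)F)C(=O)O1 | intermediate
21 | (2S)-2-[(1R)-1-carboxy-11-{[(2R)-3-carboxy-2-(trifluoroacetoxy)propanoyl]oxy}undecyl]-5-oxooxolane-2-carboxylic acid | O=C(O)C[C@@H](OC(=O)C(F)(F)F)C(=O)OCCCCCCCCCC[C@@H](C(=O)O)[C@]1(C(=O)O)CCC(=O)O1 | intermediate (not isolated)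
22 | (2S)-2-[(1R)-1-carboxy-11-{[(2R)-3-carboxy-2-hydroxypropanoyl]oxy}undecyl]-5-oxooxolane-2-carboxylic acid | O=C(O)C[C@@H](O)C(=O)OCCCCCCCCCC[C@@H](C(=O)O)[C@]1(C(=O)O)CCC(=O)O1 | target

**Total step count:** 11
**Longest linear sequence:** 7 steps (2, 3, 5, 6, 7, 8, 11)

**The three steps most likely to fail**

**Step 6 (the proposed new coupling).**
- CuH may reduce ketone 3 directly.
- The chair from the Z-allylcopper may compete and erode the anti:syn ratio.
- The facial sense is unproven.

The fallback uses known chemistry only. It sets out from Grignard reagent 10 and comes back to the route at diacid 14, so steps 6 and 7 are both bypassed. Reagent 10 is coupled with ethyl 6-bromohexanoate (Li2CuCl4 cat., THF/NMP, 0 °C) to give ethyl 12-{[tert-butyl(diphenyl)silyl]oxy}dodecanoate F1. Me2AlSEt (from Me3Al and EtSH, CH2Cl2) converts it into the S-ethyl thioester F2. LDA and then Me3SiCl (THF, −78 °C) give the (Z)-silyl ketene thioacetal F3. The next reaction is the established anti-selective Mukaiyama aldol addition of such thioacetals to α-keto esters under Sn(OTf)2/bis(oxazoline) catalysis (10 mol %, CH2Cl2, −78 °C, ligand antipode chosen for the (S)-carbinol). Run with dimethyl 2-oxoglutarate, it gives after desilylating work-up the open anti aldol adduct F4. Catalytic p-TsOH closes F4 to the lactone thioester F5. LiOH in aqueous THF followed by acidification to pH 2, on which the lactone re-closes, delivers 14.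

**Step 11 (acylation of the unprotected hydroxy diacid).**
- Some 4-ester regioisomer may form.
- The free acids may enter mixed-anhydride exchange and oligomerise.

The fallback removes the regiochemical choice by protection. It sets out from 14 and 19 and comes back at 22. Diacid 14 is benzylated (BnBr, Cs2CO3, DMF) to the dibenzyl ester of 14 F7 and desilylated (HF·pyridine, THF) to the dibenzyl ester alcohol F8. In parallel, 19 is tied up with 2,2-dimethoxypropane (cat. p-TsOH) as the dioxolanone acid F9, in which C1 and the hydroxyl are blocked. The free C4 acid is benzylated (BnBr, Et3N, acetone) to the dioxolanone benzyl ester F10. Aqueous acetic acid then removes the acetonide to give 4-benzyl (R)-malate F11, whose only free acid is C1. Mitsunobu esterification of F8 with F11 (PPh3, DIAD, THF, 0 °C) gives the tribenzyl ester of 22 F12. Hydrogenolysis (H2, Pd/C, EtOAc) gives 22.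

**Step 7 (double oxidative unmasking).**
- The furan degradation may stall at ene-dione or keto acid stages.
- The silyl ether may be attacked on long exposure.
- The transient α-branched aldehyde may epimerise.

The fallback replaces the single RuO4 operation by a staged sequence with an isolated intermediate. It sets out from 13 and comes back at 14. Ozone in CH2Cl2/MeOH at −78 °C followed by Me2S cleaves both π systems but stops at the aldehyde level on the vinyl side, giving the aldehyde acid F6. A separate Pinnick oxidation (NaClO2, NaH2PO4, 2-methylbut-2-ene, t-BuOH/H2O, 0 °C) then takes F6 to 14 under buffered conditions that do not enolise the methine.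

**Further compounds**
F1 | step 6 | ethyl 12-{[tert-butyl(diphenyl)silyl]oxy}dodecanoate | CCOC(=O)CCCCCCCCCCCO[Si](c1ccccc1)(c1ccccc1)C(C)(C)C
F2 | step 6 | S-ethyl 12-{[tert-butyl(diphenyl)silyl]oxy}dodecanethioate | CCSC(=O)CCCCCCCCCCCO[Si](c1ccccc1)(c1ccccc1)C(C)(C)C
F3 | step 6 | {[(1Z)-12-{[tert-butyl(diphenyl)silyl]oxy}-1-(ethylsulfanyl)dodec-1-en-1-yl]oxy}trimethylsilane | CCS/C(O[Si](C)(C)C)=C\CCCCCCCCCCO[Si](c1ccccc1)(c1ccccc1)C(C)(C)C
F4 | step 6 | dimethyl (2S)-2-[(2R)-12-{[tert-butyl(diphenyl)silyl]oxy}-1-(ethylsulfanyl)-1-oxododecan-2-yl]-2-hydroxypentanedioate | CC(C)(C)[Si](c1ccccc1)(c1ccccc1)OCCCCCCCCCC[C@@H](C(=O)SCC)[C@](O)(C(=O)OC)CCC(=O)OC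
F5 | step 6 | methyl (2S)-2-[(2R)-12-{[tert-butyl(diphenyl)silyl]oxy}-1-(ethylsulfanyl)-1-oxododecan-2-yl]-5-oxooxolane-2-carboxylate | CC(C)(C)[Si](c1ccccc1)(c1ccccc1)OCCCCCCCCCC[C@@H](C(=O)SCC)[C@]1(C(=O)OC)CCC(=O)O1
F6 | step 7 | (2S)-2-[(2R)-12-{[tert-butyl(diphenyl)silyl]oxy}-1-oxododecan-2-yl]-5-oxooxolane-2-carboxylic acid | CC(C)(C)[Si](c1ccccc1)(c1ccccc1)OCCCCCCCCCC[C@@H](C=O)[C@]1(C(=O)O)CCC(=O)O1
F7 | step 11 | benzyl (2S)-2-[(2R)-1-(benzyloxy)-12-{[tert-butyl(diphenyl)silyl]oxy}-1-oxododecan-2-yl]-5-oxooxolane-2-carboxylate | CC(C)(C)[Si](c1ccccc1)(c1ccccc1)OCCCCCCCCCC[C@@H](C(=O)OCc1ccccc1)[C@]1(C(=O)OCc2ccccc2)CCC(=O)O1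
F8 | step 11 | benzyl (2S)-2-[(2R)-1-(benzyloxy)-12-hydroxy-1-oxododecan-2-yl]-5-oxooxolane-2-carboxylate | OCCCCCCCCCC[C@@H](C(=O)OCc1ccccc1)[C@]1(C(=O)OCc2ccccc2)CCC(=O)O1
F9 | step 11 | [(4R)-2,2-dimethyl-5-oxo-1,3-dioxolan-4-yl]acetic acid | O=C(O)C[C@H]1OC(C)(C)OC1=O
F10 | step 11 | benzyl [(4R)-2,2-dimethyl-5-oxo-1,3-dioxolan-4-yl]acetate | O=C(C[C@H]1OC(C)(C)OC1=O)OCc1ccccc1
F11 | step 11 | (2R)-4-(benzyloxy)-2-hydroxy-4-oxobutanoic acid | O=C(OCc1ccccc1)C[C@@H](O)C(=O)O
F12 | step 11 | tribenzyl ester of 22 | O=C(OCc1ccccc1)C[C@@H](O)C(=O)OCCCCCCCCCC[C@@H](C(=O)OCc1ccccc1)[C@]1(C(=O)OCc2ccccc2)CCC(=O)O1
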